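Remark: the target has upper unit rings A, C, B and lower unit rings D, F, E. (+)-Gallocatechin is taken as a commercial natural product. In names, ArB = 3,4,5-tris(benzyloxy)phenyl and ArD = (2R,3S)-3,5,7-tris(benzyloxy)-8-bromo-2-ArB-chroman-6-yl.

## Structural features

The target consists of two gallocatechin units, each a chroman (pyran ring C or F fused to a phloroglucinol-type ring A or D) with a pyrogallol ring (B or E) at C2 and a hydroxyl at C3. The units are joined by one C–C bond from C4 of the upper unit to C6 of ring D, not to the more usual C8. There are five stereocentres: C2, C3 and C4 stand next to each other in ring C (2R,3S,4R; 2,3-trans-3,4-trans, all three substituents equatorial on the half-chair), and C2 and C3 of the lower unit are 2R,3S (trans). The pyrogallol rings oxidise readily in air and base, the interflavan bond ionises at C4 under acid, and the free phenols can epimerise at C2 in base. The real difficulty is twofold: C6 of ring D is the less nucleophilic and more hindered of its two free positions, and C4 is a diarylmethine between four ortho oxygens whose configuration is only weakly biased when it is made by attack on a C4 cation of a 2,3-trans unit. The key step exploits the fact that O1–C8a–C4a–C4 of ring C is the skeleton of an ortho-quinone methide of ring A, whose methide carbon C4 can already carry ring D. The other two ring atoms, C2 and C3 with its oxygen, then arrive as one two-carbon aldehyde that closes ring C. Because the required ring C is the all-equatorial one, C3 and C2 can be relayed from C4.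

## Logic of the disconnections

24 from 23. No skeletal bond is cut; the twelve O–CH2Ph bonds and the C8–Br bond of ring D are formed in the reverse sense. Reason: the free polyphenol is too fragile to carry through. Gain: every earlier intermediate is an oxidation-stable ether. Demand: one neutral reductive operation must remove benzyl groups and bromine together.

23 from 21. The C2–H bond of ring C is cut. Reason: with C2 at the ketone oxidation level, ring B can enter as a nucleophile and C2 is set last by the ring itself. Gain: one stereocentre less. Demand: axial hydride delivery to an oxocarbenium ion without loss of the C3 proton.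

21 from 15 and 18. The bond from C2 to ring B is cut. Gain: ring B leaves as a simple aryl bromide and the rest is a dihydrocoumarin. Demand: a single addition to a lactone without enolisation at C3.

15 from 14. Only the oxidation level of C2 changes. Demand: an oxidant that spares electron-rich arenes and the doubly benzylic C4–H.

14 from 9 and 10 (key disconnection). The C3–C4 bond and the O1–C2 bond are cut, ring C is opened, and the stereocentres C3 and C4 disappear together. In one sentence: ring C is closed by an amine-catalysed oxa-[4+2] annulation of the ortho-quinone methide 11, which already carries the whole lower unit on its methide carbon, with 10. Gain: the precursor 9 has no stereochemical content at the future C4, and 10 is a two-carbon commodity. Demand: face selectivity at the methide carbon and at the enamine carbon must come from the catalyst, and the ring A hydroxyl must be the only free phenol.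

9 from 4 and 6. The bond between the carbinol carbon (future C4) and C6 of ring D is cut as a carbonyl addition. Reason: the 4→6 connectivity is then decided by the position of a halogen on ring D and not by competition between C6 and C8 for a cation. Gain: two fragments of similar size, no stereochemical demand. Demand: metalation at C6 beside C8–Br, and the phenol of 6 must not quench the aryl metal.

4 from 3, 3 from 2, 2 from 1. The C6–I bond, the C8–Br bond and six O–benzyl bonds are cut. Reason: electrophiles prefer C8, so bromine enters first and stays as a blocking group that the last step removes; iodine can then enter only at C6. 1 supplies both lower-unit stereocentres.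

6 from 5; 18 from 17; 17 from 16. Only protecting-group bonds on commercial aromatics are cut, so that every hydroxyl carries benzyl at the end.

## Other disconnections considered

Alternative 1: the interflavan bond C4–C6 is cut last, with C4 as the electrophile. Forward: oxidation of 2 at C4 (DDQ, 2-ethoxyethanol) to the 4-(2-ethoxyethoxy) ether A1, then Lewis-acid Friedel–Crafts union of A1 with 3 to give 23. This is the first route to come to mind and the shortest. Grounds against it: the bond must form at C6, the hindered and less nucleophilic position of a bromine-deactivated ring, so self-condensation of A1 through its own C8 should compete. The C4 cation of a 2,3-trans unit has its C2 and C3 substituents on opposite faces, so both C4 epimers are expected. Two equivalents of 1 are consumed. It is also the conventional disconnection.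

Alternative 2: the same bond with reversed polarity. Forward: addition of 7 to the flavan-4-one A2 gives the tertiary C4 carbinol A3, which is deoxygenated by hydride transfer to the C4 cation. Grounds against it: hydride should enter anti to the C3 benzyloxy group, which leaves ring D cis to it. The product would be the 3,4-cis epimer A4 and not 23. A2 is also a hindered, enolisable β-aryloxy ketone that can open to a chalcone under basic organometallics.

Alternative 3: the same two bonds as in the chosen plan, but with ring B included. Forward: thermal hetero-Diels–Alder reaction of 11 with the (E)-styrylboronate A5 to give the 3-boryl flavan A6, then C–B oxidation with retention. It would set C2, C3 and C4 at once and save three steps. Grounds against it: an alkenylboronate is a weakly polarised 2π partner for an inverse-demand cycloaddition. Its regiochemistry would rest only on the modest donor power of ArB. No catalyst has a handle on either partner, so the face at C4 would depend on remote stereocentres. The chosen plan uses an established reaction class with catalyst control, and its extra steps are routine.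

Key step: step 6

## Steps

Step 1
Reactants: 1 (+)-gallocatechin
Product: 2 (2R,3S)-3,5,7-tris(benzyloxy)-2-ArB-chromane (hexa-O-benzylgallocatechin)
Conditions: BnBr (7.5 equiv), NaH (7 equiv), n-Bu4NI (cat.), DMF, −20 °C to rt, argon
Reagents that add atoms: benzyl bromide, BrCc1ccccc1
Why: Williamson etherification of the five phenols and the C3 alkoxide; no stereocentre is touched, and low temperature with fast O-alkylation should keep C2 epimerisation and C-benzylation of ring D in check.

Step 2
Reactants: 2 hexa-O-benzylgallocatechin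
Product: 3 (2R,3S)-8-bromo-3,5,7-tris(benzyloxy)-2-ArB-chromane
Conditions: NBS (1.05 equiv), CH2Cl2, −78 °C to 0 °C
Reagents that add atoms: N-bromosuccinimide, O=C1CCC(=O)N1Br
Why: Electrophilic aromatic bromination; in 5,7-dialkoxychromans C8 (ortho to O1 and O7, para to O5) is the most nucleophilic position, so one equivalent should enter there and block it.

Step 3
Reactants: 3 8-bromo-hexa-O-benzylgallocatechin
Product: 4 (2R,3S)-8-bromo-6-iodo-3,5,7-tris(benzyloxy)-2-ArB-chromane
Conditions: NIS (1.2 equiv), CF3CO2H (10 mol %), CH2Cl2/MeCN, 0 °C to rt, dark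
Reagents that add atoms: N-iodosuccinimide, O=C1CCC(=O)N1I
Why: Acid-activated iodination of the only free position of ring D, C6 between two benzyloxy groups, which remains more electron-rich than ring E; the 4→6 connectivity is thereby stored as a C–I bond.

Step 4
Reactants: 5 2,4,6-trihydroxybenzaldehyde
Product: 6 2,4-bis(benzyloxy)-6-hydroxybenzaldehyde
Conditions: BnBr (2.1 equiv), K2CO3 (2.2 equiv), DMF, rt
Reagents that add atoms: benzyl bromide, BrCc1ccccc1
Why: Selective Williamson etherification; the hydroxyl that is hydrogen-bonded to the aldehyde is the least reactive and should remain, giving the ortho-hydroxy aldehyde that becomes ring A.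

Step 5
Reactants: 4 8-bromo-6-iodo-hexa-O-benzylgallocatechin; 6 2,4-bis(benzyloxy)-6-hydroxybenzaldehyde
Product: 9 [2,4-bis(benzyloxy)-6-hydroxyphenyl](ArD)methanol as both carbinol epimers, via arylmagnesium chloride 7 (not isolated), via chloromagnesium phenoxide 8 (not isolated)
Conditions: 4, i-PrMgCl·LiCl (1.1 equiv), THF, −20 °C to 0 °C; 6, i-PrMgCl·LiCl (1.0 equiv), THF, −40 °C; combine, −40 °C to rt; pH 7 phosphate buffer; crude 9 used directly
Reagents that add atoms: none
Why: Iodine–magnesium exchange is much faster at C–I than at C–Br and gives 7; 1,2-addition of 7 to the magnesium-chelated salicylaldehyde 8 (deprotonated first so that the phenol does not quench 7) gives the benzhydrol. The carbinol centre forms without control and is erased in step 6.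

Step 6
Reactants: 9 [2,4-bis(benzyloxy)-6-hydroxyphenyl](ArD)methanol; 10 benzyloxyacetaldehyde
Product: 14 3,4-trans-3,5,7-tris(benzyloxy)-4-ArD-chroman-2-ol (C3 and C4 as in the target; both anomers), via ortho-quinone methide 11 (not isolated), via E-enamine 12 (not isolated), via cyclic N,O-aminal 13 (not isolated)
Conditions: (R)-α,α-diphenylprolinol trimethylsilyl ether (20 mol %), PhCO2H (20 mol %), 10 (3 equiv, slow addition), CHCl3, 0 °C to rt
Reagents that add atoms: water (released in the flask on ionisation of 9 and on enamine formation; re-enters on hydrolysis of 13), O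
Why: Benzoic acid ionises the doubly donor-stabilised benzhydrol 9 to the ortho-quinone methide 11 while the amine condenses with 10 to the E-enamine 12; the enamine carbon attacks the methide carbon (future C4) in an asynchronous inverse-electron-demand oxa-[4+2] cycloaddition driven by re-aromatisation of ring A, and the phenoxide oxygen closes ring C on the iminium carbon (second bond of the cycloaddition; 6-exo-trig on C=N if stepwise) to give aminal 13, which water hydrolyses to lactol 14 with release of the catalyst. The closest known reaction type is the aminocatalytic oxa-Diels–Alder reaction of aldehydes with ortho-quinone methides generated in situ from ortho-hydroxybenzhydrols, which leads to trans-3,4-disubstituted chroman-2-ols. C3 is set by the catalyst: the diphenyl(silyloxy)methyl group shields one face of the s-trans E-enamine, and the R catalyst is chosen because the open face then gives the target configuration at C3. C4 is set relative to C3 by the endo approach of the enamine nitrogen over the quinone methide with ring D in the outside position, which places the C3 benzyloxy group and the C4 aryl group trans. Regioselectivity (C3 to C4, O1 to C2) follows from the polarity of the enamine and the quinone methide, and closure on O1 is secured because the ring A hydroxyl is the only free phenol. C3 stays epimerisable through the open hydroxy aldehyde and the 3,4-trans diequatorial arrangement is the thermodynamic one, so only the face at C4 cannot be corrected later. The stereocentres of the lower unit are remote and are not expected to influence the outcome.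

Step 7
Reactants: 14 3,4-trans-3,5,7-tris(benzyloxy)-4-ArD-chroman-2-ol
Product: 15 3,4-trans-3,5,7-tris(benzyloxy)-4-ArD-chroman-2-one
Conditions: n-Pr4N[RuO4] (5 mol %), NMO (1.5 equiv), 4 Å molecular sieves, CH2Cl2, rt
Reagents that add atoms: none
Why: Perruthenate-catalysed (Ley–Griffith) oxidation of the lactol to the dihydrocoumarin; C4 is untouched, and C3, now α to a lactone carbonyl, keeps or reaches the more stable 3,4-trans arrangement.

Step 8
Reactants: 16 5-bromo-1,2,3-trimethoxybenzene
Product: 17 5-bromobenzene-1,2,3-triol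
Conditions: BBr3 (3.5 equiv), CH2Cl2, −78 °C to rt; H2O
Reagents that add atoms: none
Why: Lewis-acid ether cleavage; bromide attacks the O-methyl carbon of the boron-activated ethers, and the aryl bromide is inert.

Step 9
Reactants: 17 5-bromobenzene-1,2,3-triol
Product: 18 5-bromo-1,2,3-tris(benzyloxy)benzene
Conditions: BnBr (3.3 equiv), K2CO3 (3.5 equiv), DMF, 50 °C, argon
Reagents that add atoms: benzyl bromide, BrCc1ccccc1
Why: Williamson etherification under argon (the triol is air-sensitive in base) gives the ring B donor with the same benzyl protection as the rest.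

Step 10
Reactants: 15 3,4-trans-3,5,7-tris(benzyloxy)-4-ArD-chroman-2-one; 18 5-bromo-1,2,3-tris(benzyloxy)benzene
Product: 21 3,4-trans-2-ArB-3,5,7-tris(benzyloxy)-4-ArD-chroman-2-ol (hemiketal in equilibrium with its open keto phenol), via aryllithium 19 (not isolated), via aryldichlorocerium 20 (not isolated)
Conditions: 18 (1.3 equiv), n-BuLi (1.25 equiv), THF, −78 °C; CeCl3 (1.4 equiv), THF, −78 °C; then 15, −78 °C; aq NH4Cl
Reagents that add atoms: none
Why: Bromine–lithium exchange and transmetalation give the weakly basic, oxophilic organocerium 20, which should add once to the lactone carbonyl without deprotonating C3; the hindered ketone of the open form resists a second addition. This is the lactone-to-hemiketal tactic of C-aryl glycoside synthesis.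

Step 11
Reactants: 21 3,4-trans-2-ArB-3,5,7-tris(benzyloxy)-4-ArD-chroman-2-ol
Product: 23 dodeca-O-benzyl-8-bromo dimer, via oxocarbenium ion 22 (not isolated)
Conditions: Et3SiH (5 equiv), BF3·OEt2 (2 equiv, promoter), CH2Cl2/MeCN, −40 °C
Reagents that add atoms: none
Why: Ionic hydrogenation; BF3 ionises the hemiketal to the 2-aryl oxocarbenium ion 22, and hydride is delivered along the axial trajectory of the half-chair that keeps the C3 benzyloxy and C4 aryl groups pseudo-equatorial. Ring B ends equatorial, so C2 is set trans to C3 (2R), as in the reduction of C-aryl hemiketals to β-C-aryl glycosides.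

Step 12
Reactants: 23 dodeca-O-benzyl-8-bromo dimer
Product: 24 target
Conditions: H2 (1 atm), Pd(OH)2/C, Et3N (1.2 equiv), THF/MeOH/H2O, rt; then AcOH, filtration under argon, lyophilisation
Reagents that add atoms: none
Why: Hydrogenolysis over Pd(OH)2/C cleaves the twelve benzyl ethers and, with Et3N as HBr acceptor, the C8–Br bond of ring D; no stereocentre is involved, and acidification before filtration protects the pyrogallol rings.

## Compound list

1 | (+)-gallocatechin, (2R,3S)-2-(3,4,5-trihydroxyphenyl)chromane-3,5,7-triol | Oc1cc(O)c2c(c1)O[C@H](c1cc(O)c(O)c(O)c1)[C@@H](O)C2 | starting material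
2 | (2R,3S)-3,5,7-tris(benzyloxy)-2-ArB-chromane | c1(OCc9ccccc9)cc(OCc9ccccc9)c2c(c1)O[C@H](c7cc(OCc9ccccc9)c(OCc9ccccc9)c(OCc9ccccc9)c7)[C@@H](OCc9ccccc9)C2 | intermediate
3 | (2R,3S)-8-bromo-3,5,7-tris(benzyloxy)-2-ArB-chromane | c1(OCc9ccccc9)cc(OCc9ccccc9)c2c(c1Br)O[C@H](c7cc(OCc9ccccc9)c(OCc9ccccc9)c(OCc9ccccc9)c7)[C@@H](OCc9ccccc9)C2 | intermediate
4 | (2R,3S)-8-bromo-6-iodo-3,5,7-tris(benzyloxy)-2-ArB-chromane | c1(OCc9ccccc9)c(I)c(OCc9ccccc9)c2c(c1Br)O[C@H](c7cc(OCc9ccccc9)c(OCc9ccccc9)c(OCc9ccccc9)c7)[C@@H](OCc9ccccc9)C2 | intermediate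
5 | 2,4,6-trihydroxybenzaldehyde | O=Cc1c(O)cc(O)cc1O | starting material
6 | 2,4-bis(benzyloxy)-6-hydroxybenzaldehyde | O=Cc1c(O)cc(OCc9ccccc9)cc1OCc9ccccc9 | intermediate
7 | ArD-magnesium chloride (as LiCl complex) | Cl[Mg]c4c(OCc9ccccc9)c(Br)c5c(c4OCc9ccccc9)C[C@H](OCc9ccccc9)[C@@H](c7cc(OCc9ccccc9)c(OCc9ccccc9)c(OCc9ccccc9)c7)O5 | intermediate
8 | chloromagnesium 3,5-bis(benzyloxy)-2-formylphenoxide | O=Cc1c(O[Mg]Cl)cc(OCc9ccccc9)cc1OCc9ccccc9 | intermediate
9 | [2,4-bis(benzyloxy)-6-hydroxyphenyl](ArD)methanol, both carbinol epimers | OC(c1c(O)cc(OCc9ccccc9)cc1OCc9ccccc9)c4c(OCc9ccccc9)c(Br)c5c(c4OCc9ccccc9)C[C@H](OCc9ccccc9)[C@@H](c7cc(OCc9ccccc9)c(OCc9ccccc9)c(OCc9ccccc9)c7)O5 | intermediate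
10 | benzyloxyacetaldehyde | O=CCOCc1ccccc1 | starting material
11 | 3,5-bis(benzyloxy)-6-(ArD-methylidene)cyclohexa-2,4-dien-1-one (ortho-quinone methide) | O=C1C=C(OCc9ccccc9)C=C(OCc9ccccc9)C1=Cc4c(OCc9ccccc9)c(Br)c5c(c4OCc9ccccc9)C[C@H](OCc9ccccc9)[C@@H](c7cc(OCc9ccccc9)c(OCc9ccccc9)c(OCc9ccccc9)c7)O5 | intermediate
12 | (R)-1-[(E)-2-(benzyloxy)ethenyl]-2-[diphenyl(trimethylsilyloxy)methyl]pyrrolidine | C[Si](C)(C)OC(c1ccccc1)(c1ccccc1)[C@H]1CCCN1/C=C/OCc1ccccc1 | intermediate
13 | 3,5,7-tris(benzyloxy)-4-ArD-2-[(R)-2-(diphenyl(trimethylsilyloxy)methyl)pyrrolidin-1-yl]chromane, 2,3-trans-3,4-trans | c1(OCc9ccccc9)cc(OCc9ccccc9)c2c(c1)O[C@H](N3CCC[C@@H]3C(c8ccccc8)(c8ccccc8)O[Si](C)(C)C)[C@@H](OCc9ccccc9)[C@@H]2c4c(OCc9ccccc9)c(Br)c5c(c4OCc9ccccc9)C[C@H](OCc9ccccc9)[C@@H](c7cc(OCc9ccccc9)c(OCc9ccccc9)c(OCc9ccccc9)c7)O5 | intermediate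
14 | 3,4-trans-3,5,7-tris(benzyloxy)-4-ArD-chroman-2-ol (3-OBn β, 4-ArD α; both anomers) | c1(OCc9ccccc9)cc(OCc9ccccc9)c2c(c1)OC(O)[C@@H](OCc9ccccc9)[C@@H]2c4c(OCc9ccccc9)c(Br)c5c(c4OCc9ccccc9)C[C@H](OCc9ccccc9)[C@@H](c7cc(OCc9ccccc9)c(OCc9ccccc9)c(OCc9ccccc9)c7)O5 | intermediate
15 | 3,4-trans-3,5,7-tris(benzyloxy)-4-ArD-chroman-2-one | c1(OCc9ccccc9)cc(OCc9ccccc9)c2c(c1)OC(=O)[C@@H](OCc9ccccc9)[C@@H]2c4c(OCc9ccccc9)c(Br)c5c(c4OCc9ccccc9)C[C@H](OCc9ccccc9)[C@@H](c7cc(OCc9ccccc9)c(OCc9ccccc9)c(OCc9ccccc9)c7)O5 | intermediate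
16 | 5-bromo-1,2,3-trimethoxybenzene | COc1cc(Br)cc(OC)c1OC | starting material
17 | 5-bromobenzene-1,2,3-triol | Oc1cc(Br)cc(O)c1O | intermediate
18 | 5-bromo-1,2,3-tris(benzyloxy)benzene | Brc1cc(OCc9ccccc9)c(OCc9ccccc9)c(OCc9ccccc9)c1 | intermediate
19 | 3,4,5-tris(benzyloxy)phenyllithium | [Li]c1cc(OCc9ccccc9)c(OCc9ccccc9)c(OCc9ccccc9)c1 | intermediate
20 | dichloro[3,4,5-tris(benzyloxy)phenyl]cerium | Cl[Ce](Cl)c1cc(OCc9ccccc9)c(OCc9ccccc9)c(OCc9ccccc9)c1 | intermediate
21 | 3,4-trans-2-ArB-3,5,7-tris(benzyloxy)-4-ArD-chroman-2-ol (hemiketal, C2 epimers, with open keto phenol) | c1(OCc9ccccc9)cc(OCc9ccccc9)c2c(c1)OC(O)(c7cc(OCc9ccccc9)c(OCc9ccccc9)c(OCc9ccccc9)c7)[C@@H](OCc9ccccc9)[C@@H]2c4c(OCc9ccccc9)c(Br)c5c(c4OCc9ccccc9)C[C@H](OCc9ccccc9)[C@@H](c7cc(OCc9ccccc9)c(OCc9ccccc9)c(OCc9ccccc9)c7)O5 | intermediate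
22 | 2-ArB-3,5,7-tris(benzyloxy)-4-ArD-3,4-dihydrochromenylium (oxocarbenium ion) | c1(OCc9ccccc9)cc(OCc9ccccc9)c2c(c1)[O+]=C(c7cc(OCc9ccccc9)c(OCc9ccccc9)c(OCc9ccccc9)c7)[C@@H](OCc9ccccc9)[C@@H]2c4c(OCc9ccccc9)c(Br)c5c(c4OCc9ccccc9)C[C@H](OCc9ccccc9)[C@@H](c7cc(OCc9ccccc9)c(OCc9ccccc9)c(OCc9ccccc9)c7)O5 | intermediate
23 | dodeca-O-benzyl-8-bromo dimer | c1(OCc9ccccc9)cc(OCc9ccccc9)c2c(c1)O[C@H](c7cc(OCc9ccccc9)c(OCc9ccccc9)c(OCc9ccccc9)c7)[C@@H](OCc9ccccc9)[C@@H]2c4c(OCc9ccccc9)c(Br)c5c(c4OCc9ccccc9)C[C@H](OCc9ccccc9)[C@@H](c7cc(OCc9ccccc9)c(OCc9ccccc9)c(OCc9ccccc9)c7)O5 | intermediate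
24 | CNP0286965.2 | Oc1cc(O)c2c(c1)O[C@H](c1cc(O)c(O)c(O)c1)[C@@H](O)[C@@H]2c1c(O)cc2c(c1O)C[C@H](O)[C@@H](c1cc(O)c(O)c(O)c1)O2 | target

## Step count and least certain steps

Total step count: 12. Longest linear sequence: 9 steps (1, 2, 3, 5, 6, 7, 10, 11, 12).

Step 6 (key step). Two processes may fail. C–C bond formation at the methide carbon, which is flanked by four ortho oxygens, may be slow, so self-aldol of 10 consumes the aldehyde. Face selectivity at C4 may be poor if the quinone methide reacts through both geometries, and C4 cannot be corrected afterwards. Fallback: this sets out from 9 and returns at 21, so steps 7 and 10 fall away. The aldehyde-derived enamine is replaced by a preformed, non-self-condensing enol silane that already contains ring B. Aryllithium 19 and 2-(benzyloxy)-N-methoxy-N-methylacetamide give 2-(benzyloxy)-1-[3,4,5-tris(benzyloxy)phenyl]ethan-1-one F1, which TMSOTf/Et3N converts into its (Z)-trimethylsilyl enol ether F2. Mukaiyama–Michael addition of F2 to 11, generated from 9 with BF3·OEt2 at −78 °C, followed by closure on the ring A phenol and desilylation, gives the hemiketal directly. C3 is equilibrated with Et3N to the 3,4-trans arrangement. The two C4 epimers are diastereomers because of the lower unit and are separated by chromatography; the required one is 21.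

Step 5. Iodine–magnesium exchange at the very electron-rich, doubly ortho-substituted C6 may be incomplete, and addition of the hindered aryl metal to the deactivated phenoxide aldehyde may be slow, so protonated arene is returned. Fallback: this sets out from 3 and returns at 9, and forms the bond from the other side. Vilsmeier–Haack formylation of 3 (POCl3, DMF) at C6 gives (2R,3S)-8-bromo-3,5,7-tris(benzyloxy)-2-ArB-chromane-6-carbaldehyde F3. Ortho-specific hydroxyalkylation of the bromomagnesium phenoxide of commercial 3,5-bis(benzyloxy)phenol (EtMgBr, toluene) with F3 gives 9. Magnesium chelation directs the attack ortho, and both ortho positions of the phenol are equivalent.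

Step 10. The tetrahedral adduct of an aryl ester may collapse to the ketone in the flask, so a second addition or enolisation at C3 may occur. Fallback: this sets out from 15 and returns at 21. Ring opening of 15 with MeNH(OMe)·HCl/i-PrMgCl gives the N-methoxy-N-methylamide of (2,3-anti)-2-(benzyloxy)-3-[2,4-bis(benzyloxy)-6-hydroxyphenyl]-3-ArD-propanoic acid F4. Its chelated tetrahedral intermediate with excess 19 cannot add twice, and work-up gives the keto phenol that closes to 21.

Step 11. The oxocarbenium ion may lose the C3 proton to give the flav-2-ene, which can disproportionate, or the Lewis acid may ionise the bond from C4 to ring D. Fallback: this sets out from 21 and returns at 23, and avoids any C2 cation. Felkin–Anh reduction of the open keto form with KBH(s-Bu)3 gives the syn carbinol 2-(benzyloxy)-3-[2,4-bis(benzyloxy)-6-hydroxyphenyl]-1-ArB-3-ArD-propan-1-ol F5. Mitsunobu closure (PPh3, DIAD) then forms the O1–C2 bond with inversion, which gives the 2,3-trans ring of 23.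

Step 12. Hydrodebromination may lag behind debenzylation as bromide accumulates on the catalyst, and the amine needed for it may promote oxidation of the pyrogallol rings on work-up. Fallback: this sets out from 23 and returns at 24, and separates the two events. Bromine–lithium exchange of 23 (n-BuLi, THF, −78 °C) and quenching with MeOH gives the dodeca-O-benzyl derivative of the target, F6. F6 is then hydrogenolysed over Pd(OH)2/C without base.

## Further compounds

F1 | step 6 | 2-(benzyloxy)-1-[3,4,5-tris(benzyloxy)phenyl]ethan-1-one | O=C(COCc9ccccc9)c1cc(OCc9ccccc9)c(OCc9ccccc9)c(OCc9ccccc9)c1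
F2 | step 6 | (Z)-2-(benzyloxy)-1-[3,4,5-tris(benzyloxy)phenyl]-1-(trimethylsilyloxy)ethene | C[Si](C)(C)O/C(=C\OCc9ccccc9)c1cc(OCc9ccccc9)c(OCc9ccccc9)c(OCc9ccccc9)c1
F3 | step 5 | (2R,3S)-8-bromo-3,5,7-tris(benzyloxy)-2-ArB-chromane-6-carbaldehyde | O=Cc4c(OCc9ccccc9)c(Br)c5c(c4OCc9ccccc9)C[C@H](OCc9ccccc9)[C@@H](c7cc(OCc9ccccc9)c(OCc9ccccc9)c(OCc9ccccc9)c7)O5
F4 | step 10 | (2,3-anti)-2-(benzyloxy)-3-[2,4-bis(benzyloxy)-6-hydroxyphenyl]-3-ArD-N-methoxy-N-methylpropanamide | CON(C)C(=O)[C@@H](OCc9ccccc9)[C@@H](c1c(O)cc(OCc9ccccc9)cc1OCc9ccccc9)c4c(OCc9ccccc9)c(Br)c5c(c4OCc9ccccc9)C[C@H](OCc9ccccc9)[C@@H](c7cc(OCc9ccccc9)c(OCc9ccccc9)c(OCc9ccccc9)c7)O5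
F5 | step 11 | (1,2-syn)-2-(benzyloxy)-3-[2,4-bis(benzyloxy)-6-hydroxyphenyl]-1-ArB-3-ArD-propan-1-ol | O[C@@H](c7cc(OCc9ccccc9)c(OCc9ccccc9)c(OCc9ccccc9)c7)[C@@H](OCc9ccccc9)[C@@H](c1c(O)cc(OCc9ccccc9)cc1OCc9ccccc9)c4c(OCc9ccccc9)c(Br)c5c(c4OCc9ccccc9)C[C@H](OCc9ccccc9)[C@@H](c7cc(OCc9ccccc9)c(OCc9ccccc9)c(OCc9ccccc9)c7)O5
F6 | step 12 | dodeca-O-benzyl derivative of the target | c1(OCc9ccccc9)cc(OCc9ccccc9)c2c(c1)O[C@H](c7cc(OCc9ccccc9)c(OCc9ccccc9)c(OCc9ccccc9)c7)[C@@H](OCc9ccccc9)[C@@H]2c4c(OCc9ccccc9)cc5c(c4OCc9ccccc9)C[C@H](OCc9ccccc9)[C@@H](c7cc(OCc9ccccc9)c(OCc9ccccc9)c(OCc9ccccc9)c7)O5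
A1 | alternative 1 | (2R,3S)-3,5,7-tris(benzyloxy)-4-(2-ethoxyethoxy)-2-ArB-chromane (C4 epimers) | CCOCCOC1c2c(OCc9ccccc9)cc(OCc9ccccc9)cc2O[C@H](c7cc(OCc9ccccc9)c(OCc9ccccc9)c(OCc9ccccc9)c7)[C@H]1OCc9ccccc9
A2 | alternative 2 | 2,3-trans-3,5,7-tris(benzyloxy)-2-ArB-chroman-4-one (hexa-O-benzyldihydromyricetin) | O=C1c2c(OCc9ccccc9)cc(OCc9ccccc9)cc2O[C@H](c7cc(OCc9ccccc9)c(OCc9ccccc9)c(OCc9ccccc9)c7)[C@H]1OCc9ccccc9
A3 | alternative 2 | 2,3-trans-3,5,7-tris(benzyloxy)-2-ArB-4-ArD-chroman-4-ol | OC1(c4c(OCc9ccccc9)c(Br)c5c(c4OCc9ccccc9)C[C@H](OCc9ccccc9)[C@@H](c7cc(OCc9ccccc9)c(OCc9ccccc9)c(OCc9ccccc9)c7)O5)c2c(OCc9ccccc9)cc(OCc9ccccc9)cc2O[C@H](c7cc(OCc9ccccc9)c(OCc9ccccc9)c(OCc9ccccc9)c7)[C@H]1OCc9ccccc9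
A4 | alternative 2 | 3,4-cis epimer of 23 | c1(OCc9ccccc9)cc(OCc9ccccc9)c2c(c1)O[C@H](c7cc(OCc9ccccc9)c(OCc9ccccc9)c(OCc9ccccc9)c7)[C@@H](OCc9ccccc9)[C@H]2c4c(OCc9ccccc9)c(Br)c5c(c4OCc9ccccc9)C[C@H](OCc9ccccc9)[C@@H](c7cc(OCc9ccccc9)c(OCc9ccccc9)c(OCc9ccccc9)c7)O5
A5 | alternative 3 | (E)-2-[2-(3,4,5-tris(benzyloxy)phenyl)ethenyl]-4,4,5,5-tetramethyl-1,3,2-dioxaborolane | CC1(C)OB(/C=C/c7cc(OCc9ccccc9)c(OCc9ccccc9)c(OCc9ccccc9)c7)OC1(C)C
A6 | alternative 3 | 2,3-trans-3,4-trans-2-ArB-5,7-bis(benzyloxy)-4-ArD-3-(4,4,5,5-tetramethyl-1,3,2-dioxaborolan-2-yl)chromane | c1(OCc9ccccc9)cc(OCc9ccccc9)c2c(c1)O[C@H](c7cc(OCc9ccccc9)c(OCc9ccccc9)c(OCc9ccccc9)c7)[C@@H](B3OC(C)(C)C(C)(C)O3)[C@@H]2c4c(OCc9ccccc9)c(Br)c5c(c4OCc9ccccc9)C[C@H](OCc9ccccc9)[C@@H](c7cc(OCc9ccccc9)c(OCc9ccccc9)c(OCc9ccccc9)c7)O5
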